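**Retrosynthetic overview**
1. The last bond made is the one between the alkyne and the (E)-olefin of the side chain (C2–C3 of the dodecatrienynyl unit). Both carbons are traced back to alkyne termini: bromoalkyne 11 (acetylide carbon with reversed polarity) and dienyne 18. A one-pot hydroboration/copper-catalysed alkynylation joins them, creates the (3E) olefin and gives the target itself.
2. Enabling feature: the en-yne C1≡C2–C3H=C4H on oxolane C5. C3=C4 has the constitution and geometry of a syn, anti-Markovnikov hydrometalated terminal alkyne, and C1≡C2 is an ethynyl group on a ring carbon that can be brominated at C2.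
3. The oxolane (the only ring, O1/C2–C5) is formed in step 3 by Mukaiyama aerobic oxidative cyclisation of hydroxy-alkene 6, which relays the carbinol derived from (S)-epichlorohydrin into the 2,5-trans relationship. The ynoate is then saturated and CH2OH is converted into C≡CBr.
4. Dienyne 18 comes from hept-6-yn-1-ol by a Z-selective Wittig reaction of its ylide with (Z)-3-bromoacrolein made in the flask.

Key step: step 11

Remark: the SMILES is read as the 2,5-trans oxolane (2R,5S) with a (3E,9Z,11Z) side chain; Co(modp)2 is the divalent cobalt complex of two 1-morpholinocarbamoyl-4,4-dimethylpentane-1,3-dionate ligands.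

**Route**

Step 1
Reactants: 1 (2S)-2-(chloromethyl)oxirane [(S)-epichlorohydrin]
Product: 3 (2S)-2-(but-3-en-1-yl)oxirane, via (2S)-1-chlorohex-5-en-2-ol 2 (not isolated)
Conditions: CH2=CHCH2MgCl, CuI (5 mol %), THF, −40 °C; H2O; then NaOH (aq.), rt
Reagents that add atoms: allylmagnesium chloride, C=CC[Mg]Cl
Why: Copper-catalysed Grignard opening of the epoxide at its CH2 terminus followed by Williamson closure of the chlorohydrin moves the oxirane along the chain without touching the stereocentre, so the (S) configuration of 1 is kept.

Step 2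
Reactants: 4 methyl prop-2-ynoate; 3 (2S)-2-(but-3-en-1-yl)oxirane
Product: 6 methyl (5S)-5-hydroxynon-8-en-2-ynoate, via methyl 3-lithioprop-2-ynoate 5 (not isolated)
Conditions: n-BuLi, THF, −78 °C; BF3·OEt2; then 3, −78 °C
Reagents that add atoms: none
Why: BF3-assisted opening of a terminal epoxide by a lithium acetylide (Yamaguchi–Hirao alkynylation) occurs at the unsubstituted carbon, the carbinol centre is carried over unchanged from 3, and the linear ynoate keeps the δ-hydroxy ester from lactonising.

Step 3
Reactants: 6 methyl (5S)-5-hydroxynon-8-en-2-ynoate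
Product: 7 methyl 4-[(2S,5S)-5-(hydroxymethyl)oxolan-2-yl]but-2-ynoate
Conditions: Co(modp)2 (10 mol %), O2 (1 atm), t-BuOOH (10 mol %), i-PrOH, 55 °C
Reagents that add atoms: dioxygen, O=O
Why: Mukaiyama aerobic oxidative cyclisation of a pent-4-en-1-ol (cobalt-mediated 5-exo closure onto the alkene, trapping of the primary radical by O2 and reduction to the alcohol) is known to give 2,5-trans-oxolanylmethanols, the existing (S) carbinol controlling the new centre through a chair-like transition state with the side chain pseudo-equatorial, while the electron-poor ynoate cannot reach the alkoxide or the radical and should remain a spectator.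

Step 4
Reactants: 7 methyl 4-[(2S,5S)-5-(hydroxymethyl)oxolan-2-yl]but-2-ynoate
Product: 8 methyl 4-[(2R,5S)-5-(hydroxymethyl)oxolan-2-yl]butanoate
Conditions: H2 (1 atm), Pd/C (10 %), EtOAc, rt
Reagents that add atoms: none
Why: Heterogeneous catalytic hydrogenation saturates the alkyne to the butanoate chain without affecting ester, ether or alcohol and without touching either stereocentre (the descriptor at C2 changes only because the ranking of its substituents changes).

Step 5
Reactants: 8 methyl 4-[(2R,5S)-5-(hydroxymethyl)oxolan-2-yl]butanoate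
Product: 9 methyl 4-[(2R,5S)-5-formyloxolan-2-yl]butanoate
Conditions: Dess–Martin periodinane, NaHCO3, CH2Cl2, 0 °C to rt
Reagents that add atoms: none
Why: Dess–Martin oxidation under bicarbonate buffer converts the primary alcohol into the α-alkoxy aldehyde without epimerising C5, and the aldehyde is used directly.

Step 6
Reactants: 9 methyl 4-[(2R,5S)-5-formyloxolan-2-yl]butanoate
Product: 10 methyl 4-[(2R,5S)-5-ethynyloxolan-2-yl]butanoate
Conditions: dimethyl (1-diazo-2-oxopropyl)phosphonate, K2CO3, MeOH, 0 °C to rt
Reagents that add atoms: dimethyl (1-diazo-2-oxopropyl)phosphonate, COP(=O)(OC)C(=[N+]=[N-])C(C)=O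
Why: Ohira–Bestmann (Seyferth–Gilbert) homologation, in which the diazomethylphosphonate anion olefinates the aldehyde and the diazoalkene loses N2 with 1,2-hydride shift, gives the terminal alkyne under K2CO3/MeOH, conditions that return the methyl ester unchanged and are mild enough to keep the C5 configuration.

Step 7
Reactants: 10 methyl 4-[(2R,5S)-5-ethynyloxolan-2-yl]butanoate
Product: 11 methyl 4-[(2R,5S)-5-(bromoethynyl)oxolan-2-yl]butanoate
Conditions: NBS, AgNO3 (10 mol %), acetone, rt, dark
Reagents that add atoms: N-bromosuccinimide, BrN1C(=O)CCC1=O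
Why: Silver-catalysed electrophilic bromination of a terminal alkyne with NBS proceeds through the silver acetylide and installs the C–Br bond that reverses the polarity of the acetylenic carbon, with ester and ether untouched.

Step 8
Reactants: 12 hept-6-yn-1-ol
Product: 13 7-iodohept-1-yne
Conditions: I2, PPh3, imidazole, CH2Cl2, 0 °C to rt
Reagents that add atoms: iodine, II
Why: Appel-type iodination (PPh3/I2/imidazole) converts the primary alcohol into the iodide by SN2 displacement of the oxyphosphonium group and leaves the terminal alkyne alone.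

Step 9
Reactants: 13 7-iodohept-1-yne
Product: 14 (hept-6-yn-1-yl)triphenylphosphonium iodide
Conditions: PPh3, MeCN, reflux
Reagents that add atoms: triphenylphosphine, c1ccc(cc1)P(c1ccccc1)c1ccccc1
Why: SN2 quaternisation of triphenylphosphine by the primary iodide gives the Wittig salt.

Step 10
Reactants: 14 (hept-6-yn-1-yl)triphenylphosphonium iodide; 15 ethyl (2Z)-3-bromoprop-2-enoate
Product: 18 (7Z,9Z)-10-bromodeca-7,9-dien-1-yne, via (hept-6-yn-1-ylidene)triphenylphosphorane 16 (not isolated), via (2Z)-3-bromoprop-2-enal 17 (not isolated)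
Conditions: 14, NaN(SiMe3)2, THF, −78 to 0 °C; 15, i-Bu2AlH, CH2Cl2, −78 °C; combine at −78 °C, then to rt
Reagents that add atoms: none
Why: One-pot half-reduction/Wittig olefination: i-Bu2AlH stops at the aluminium hemiacetal at −78 °C, which releases the configurationally labile (Z)-enal 17 only when the non-stabilised ylide 16 is present, and the kinetically controlled cis-oxaphosphetane should then give the new (7Z) olefin while the (Z)-bromoalkene geometry of 15 is carried through.

Step 11
Reactants: 18 (7Z,9Z)-10-bromodeca-7,9-dien-1-yne; 11 methyl 4-[(2R,5S)-5-(bromoethynyl)oxolan-2-yl]butanoate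
Product: 20 methyl 4-[(2R,5S)-5-[(3E,9Z,11Z)-12-bromododeca-3,9,11-trien-1-yn-1-yl]oxolan-2-yl]butanoate, via (E)-alkenylbis(3-methylbutan-2-yl)borane 19 (not isolated)
Conditions: Sia2BH (from BH3·THF and 2-methylbut-2-ene, THF, 0 °C), 18, 0 °C; then 11, Cu(acac)2 (5 mol %), NaOMe (1 M in MeOH), THF, −15 °C to rt
Reagents that add atoms: none
Why: Disiamylborane adds B–H syn and anti-Markovnikov across the terminal alkyne of 18 to give (E)-alkenylborane 19; methoxide turns 19 into a borate that hands the alkenyl group to copper with retention, and the alkenylcopper is captured at the C–Br bond of 11 (oxidative addition to trivalent copper, then reductive elimination), which forms the sp–sp2 bond and regenerates monovalent copper. The closest known reaction type is the copper-mediated coupling of (E)-alkenyldialkylboranes with 1-bromoalkynes to (E)-1,3-enynes, here a union of two former alkyne termini made possible by polarity reversal of the acetylide carbon as its bromide. No ring is closed and no stereocentre is formed; the (3E) geometry is controlled by the syn hydroboration and its retention through boron-to-copper transfer and coupling, and the (2R,5S), (9Z) and (11Z) elements are spectators. The step needs chemoselective hydroboration of the alkyne in the presence of the (Z,Z)-bromodiene, which the bulk of the dialkylborane and the electron-poor, 1,2-disubstituted character of the diene should secure, and transfer of the sp2 group in preference to the secondary alkyl groups, which is the normal order for borate-to-copper exchange. It also needs coupling at the alkynyl bromide and not at the dienyl bromide, which the palladium-free, low-temperature conditions should secure, and the methyl ester is indifferent to methoxide.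

**Compound list**
1 | (2S)-2-(chloromethyl)oxirane [(S)-epichlorohydrin] | ClC[C@@H]1CO1 | starting material
2 | (2S)-1-chlorohex-5-en-2-ol | ClC[C@@H](O)CCC=C | intermediate (not isolated)
3 | (2S)-2-(but-3-en-1-yl)oxirane | C=CCC[C@H]1CO1 | intermediate
4 | methyl prop-2-ynoate (methyl propiolate) | COC(=O)C#C | starting material
5 | methyl 3-lithioprop-2-ynoate | COC(=O)C#C[Li] | intermediate (not isolated)
6 | methyl (5S)-5-hydroxynon-8-en-2-ynoate | COC(=O)C#CC[C@@H](O)CCC=C | intermediate
7 | methyl 4-[(2S,5S)-5-(hydroxymethyl)oxolan-2-yl]but-2-ynoate | COC(=O)C#CC[C@@H]1CC[C@@H](CO)O1 | intermediate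
8 | methyl 4-[(2R,5S)-5-(hydroxymethyl)oxolan-2-yl]butanoate | COC(=O)CCC[C@@H]1CC[C@@H](CO)O1 | intermediate
9 | methyl 4-[(2R,5S)-5-formyloxolan-2-yl]butanoate | COC(=O)CCC[C@@H]1CC[C@@H](C=O)O1 | intermediate
10 | methyl 4-[(2R,5S)-5-ethynyloxolan-2-yl]butanoate | COC(=O)CCC[C@@H]1CC[C@@H](C#C)O1 | intermediate
11 | methyl 4-[(2R,5S)-5-(bromoethynyl)oxolan-2-yl]butanoate | COC(=O)CCC[C@@H]1CC[C@@H](C#CBr)O1 | intermediate
12 | hept-6-yn-1-ol | OCCCCCC#C | starting material
13 | 7-iodohept-1-yne | ICCCCCC#C | intermediate
14 | (hept-6-yn-1-yl)triphenylphosphonium iodide | C#CCCCCC[P+](c1ccccc1)(c1ccccc1)c1ccccc1.[I-] | intermediate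
15 | ethyl (2Z)-3-bromoprop-2-enoate | CCOC(=O)/C=C\Br | starting material
16 | (hept-6-yn-1-ylidene)triphenylphosphorane | C#CCCCCC=P(c1ccccc1)(c1ccccc1)c1ccccc1 | intermediate (not isolated)
17 | (2Z)-3-bromoprop-2-enal | O=C/C=C\Br | intermediate (not isolated)
18 | (7Z,9Z)-10-bromodeca-7,9-dien-1-yne | C#CCCCC/C=C\C=C/Br | intermediate
19 | [(1E,7Z,9Z)-10-bromodeca-1,7,9-trien-1-yl]bis(3-methylbutan-2-yl)borane | CC(C)C(C)B(/C=C/CCCC/C=C\C=C/Br)C(C)C(C)C | intermediate (not isolated)
20 | methyl 4-[(2R,5S)-5-[(3E,9Z,11Z)-12-bromododeca-3,9,11-trien-1-yn-1-yl]oxolan-2-yl]butanoate | COC(=O)CCC[C@@H]1CC[C@@H](C#C/C=C/CCCC/C=C\C=C/Br)O1 | target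

**Step count**
Total steps: 11 (steps 1–7 to bromoalkyne 11, steps 8–10 to dienyne 18, step 11 the union). Longest linear sequence: 8 steps (steps 1–7, then step 11).

**Steps most likely to fail**

Step 11. Hydroboration may not discriminate fully between the alkyne and the bromodiene. Boron-to-copper transfer may be slow, so that protodeboronation or alkenyl homocoupling takes over. Halogen–metal exchange at the bromoalkyne may lead to the symmetrical diyne. The fallback sets out from 18 and comes back at 20. Hydrozirconation of 18 with Cp2Zr(H)Cl (THF, rt) and iodinolysis with I2 at 0 °C should give (1E,7Z,9Z)-10-bromo-1-iododeca-1,7,9-triene F1. F1 is then coupled with terminal alkyne 10 (taken before step 7) under Sonogashira conditions (PdCl2(PPh3)2, CuI, Et3N, THF, rt). Zerovalent palladium inserts into the alkenyl C–I bond much faster than into the dienyl C–Br bond, so 20 should result directly.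

Step 3. Oxidation or radical addition at the ynoate or its propargylic CH2 may compete with ring closure, and trans selectivity may be incomplete. The fallback sets out from 3 and comes back at 10, and removes the unsaturated ester from the cyclisation substrate.
- CuI-catalysed opening of 3 with [3-(tert-butyldimethylsilyloxy)propyl]magnesium bromide (THF, −30 °C) should give (5R)-1-[(tert-butyldimethylsilyl)oxy]non-8-en-5-ol F2.
- The same Co(modp)2/O2 cyclisation, now on a substrate carrying only a silyl ether, should give [(2S,5R)-5-{4-[(tert-butyldimethylsilyl)oxy]butyl}oxolan-2-yl]methanol F3.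
- Dess–Martin oxidation gives (2S,5R)-5-{4-[(tert-butyldimethylsilyl)oxy]butyl}oxolane-2-carbaldehyde F4.
- Ohira–Bestmann homologation gives tert-butyl{4-[(2R,5S)-5-ethynyloxolan-2-yl]butoxy}dimethylsilane F5.
- Bu4NF in THF frees 4-[(2R,5S)-5-ethynyloxolan-2-yl]butan-1-ol F6.
- TEMPO/PhI(OAc)2 in MeCN–H2O oxidises it to 4-[(2R,5S)-5-ethynyloxolan-2-yl]butanoic acid F7.
- Me3SiCHN2 in MeOH/toluene esterifies F7 to 10.

Step 10. The (Z)-bromoenal may isomerise to the E form or be over-reduced before it meets the ylide, and Z selectivity of the olefination may erode in the presence of aluminium salts. The fallback sets out from 12 and comes back at 18, and builds the diene in the opposite direction with isolable intermediates.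
- Dess–Martin oxidation of 12 gives hept-6-ynal F8.
- Still–Gennari olefination (methyl bis(2,2,2-trifluoroethyl)phosphonoacetate, KN(SiMe3)2, 18-crown-6, THF, −78 °C) should give methyl (2Z)-non-2-en-8-ynoate F9.
- i-Bu2AlH (CH2Cl2, −78 °C) reduces it to (2Z)-non-2-en-8-yn-1-ol F10.
- MnO2 (CH2Cl2, 0 °C) gives (2Z)-non-2-en-8-ynal F11.
- Z-selective Wittig bromomethylenation with (bromomethyl)triphenylphosphonium bromide and KOt-Bu (THF, −78 °C) should give 18.

Further compounds
F1 | step 11 | (1E,7Z,9Z)-10-bromo-1-iododeca-1,7,9-triene | I/C=C/CCCC/C=C\C=C/Br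
F2 | step 3 | (5R)-1-[(tert-butyldimethylsilyl)oxy]non-8-en-5-ol | CC(C)(C)[Si](C)(C)OCCCC[C@@H](O)CCC=C
F3 | step 3 | [(2S,5R)-5-{4-[(tert-butyldimethylsilyl)oxy]butyl}oxolan-2-yl]methanol | CC(C)(C)[Si](C)(C)OCCCC[C@@H]1CC[C@@H](CO)O1
F4 | step 3 | (2S,5R)-5-{4-[(tert-butyldimethylsilyl)oxy]butyl}oxolane-2-carbaldehyde | CC(C)(C)[Si](C)(C)OCCCC[C@@H]1CC[C@@H](C=O)O1
F5 | step 3 | tert-butyl{4-[(2R,5S)-5-ethynyloxolan-2-yl]butoxy}dimethylsilane | CC(C)(C)[Si](C)(C)OCCCC[C@@H]1CC[C@@H](C#C)O1
F6 | step 3 | 4-[(2R,5S)-5-ethynyloxolan-2-yl]butan-1-ol | OCCCC[C@@H]1CC[C@@H](C#C)O1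
F7 | step 3 | 4-[(2R,5S)-5-ethynyloxolan-2-yl]butanoic acid | OC(=O)CCC[C@@H]1CC[C@@H](C#C)O1
F8 | step 10 | hept-6-ynal | C#CCCCCC=O
F9 | step 10 | methyl (2Z)-non-2-en-8-ynoate | C#CCCCC/C=C\C(=O)OC
F10 | step 10 | (2Z)-non-2-en-8-yn-1-ol | C#CCCCC/C=C\CO
F11 | step 10 | (2Z)-non-2-en-8-ynal | C#CCCCC/C=C\C=O
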